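**Plan**

1. Numbering and faces: eudesmane numbering; ring A = C1–C2–C3(O-angeloyl)–C4(OH)(CH3)–C5–C10(CH3), ring B = C5=C6–C7(acrylate)–C8–C9–C10; β is the face of the C10 methyl.
2. Retrosynthesis: first the two ester C–O bonds and the C12 oxidation level, then C3–H. What remains in ring A is an α-ketol (C3 ketone next to the C4 tertiary carbinol) whose carbinol carbon C4 sits on alkene carbon C5, so the C4–C5 bond is cut by a retro α-ketol shift to a five-membered 1-acetyl-1-hydroxy ring (C3, C2, C1, C10, C5) with C5 bonded to C3.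
3. Further cuts: C3–C4 (acetyl anion equivalent onto a bicyclic enone), C3–C5 together with C5=C6 (ketyl–nitrile closure, dehydration) and C10–C1 (Michael addition to acrylonitrile).
4. Forward: ring B is bought as (+)-dihydrocarvone and its isopropenyl methyl is oxygenated; a five-membered ring is fused on (C10–C1, then C3–C5); the acetyl unit is added and the five-membered ring is expanded to ring A; reduction, angeloylation and oxidation of C12 to the methyl ester follow.
5. Stereochemistry: C7 from dihydrocarvone; C10 from the (R)-1-phenylethylamine imine; the C3 carbinol, set anti to the C10 methyl, is relayed to C4 by the chelated 1,2-shift; C3 is then reset by axial hydride attack; the Z-alkene comes from angelic acid.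

Key step: step 8

Remark: commercial (+)-dihydrocarvone carries some of its C2 epimer; both epimers converge at the imine/enamine stage of step 4, so only the (2R,5R) isomer is drawn for compounds 1 to 5.

**Route**

Step 1
Reactants: 1 (+)-dihydrocarvone
Product: 2 (2R,5R)-5-(3-chloroprop-1-en-2-yl)-2-methylcyclohexan-1-one
Conditions: Ca(OCl)2, CO2 (dry ice), CH2Cl2/H2O, 0 °C
Reagents that add atoms: calcium hypochlorite, [Ca+2].[O-]Cl.[O-]Cl
Why: Ene-type allylic chlorination by HOCl should take place only at the electron-rich 1,1-disubstituted alkene, with the double bond shifting into the former methyl group, while the ketone and the C7 center are untouched in the buffered two-phase medium.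

Step 2
Reactants: 2 allylic chloride
Product: 4 (2R,5R)-5-(3-hydroxyprop-1-en-2-yl)-2-methylcyclohexan-1-one, via allylic acetate 3 (not isolated)
Conditions: KOAc, NaI (cat.), DMF, 60 °C; then K2CO3 (cat.), MeOH, rt
Reagents that add atoms: potassium acetate, CC(=O)[O-].[K+]
Why: SN2 displacement of the primary allylic chloride by acetate (SN2 and SN2' give the same product here) followed by transesterification with methanol should give the allylic alcohol.

Step 3
Reactants: 4 allylic alcohol
Product: 5 (2R,5R)-5-{3-[(tert-butyldiphenylsilyl)oxy]prop-1-en-2-yl}-2-methylcyclohexan-1-one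
Conditions: TBDPSCl, imidazole, DMF, rt
Reagents that add atoms: tert-butyl(chloro)diphenylsilane, CC(C)(C)[Si](Cl)(c1ccccc1)c1ccccc1
Why: Standard silylation of a primary alcohol gives a robust ether that masks the future ester carbon C12 through the organolithium, Lewis acid and acylation steps.

Step 4
Reactants: 5 silyl ether ketone; 6 (R)-1-phenylethylamine; 7 acrylonitrile
Product: 10 keto nitrile with C10 quaternary (S), via imine 8 (not isolated), via Michael adduct imine 9 (not isolated)
Conditions: 6, TsOH (cat.), PhMe, reflux (Dean–Stark); 7, THF, 60 °C; then 20% aq. AcOH, rt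
Reagents that add atoms: water, O
Why: Asymmetric Michael addition of a chiral imine through its more substituted secondary enamine tautomer, in a compact aza-ene-like transition state on the enamine face anti to the phenyl group, so that the (R)-auxiliary should set C10 as S with the cyanoethyl chain trans to the C7 side chain while both C2 epimers of 5 converge.

Step 5
Reactants: 10 keto nitrile
Product: 12 cis-fused bicyclic α-ketol (C5 hydroxyl and C3 ketone), via hydroxy imine 11 (not isolated)
Conditions: SmI2 (2.5 equiv), t-BuOH, THF, hv (visible light), rt; then 1 M HCl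
Reagents that add atoms: water, O
Why: Intramolecular ketyl–nitrile reductive coupling (5-exo attack of the samarium ketyl at C5 on the nitrile carbon C3) gives an α-hydroxy imine that is hydrolysed on work-up; the cis ring fusion expected at C5 is of no consequence because C5 becomes sp2 in step 6.

Step 6
Reactants: 12 α-ketol
Product: 13 bicyclic enone (C3 ketone conjugated with C5=C6)
Conditions: SOCl2, pyridine, CH2Cl2, 0 °C
Reagents that add atoms: none
Why: E2 dehydration of the tertiary α-ketol through its chlorosulfite can only proceed toward C6 (C10 is quaternary and C3 is the carbonyl) and gives the conjugated enone, the classical dehydration of tertiary α-hydroxy ketones.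

Step 7
Reactants: 13 enone; 14 ethyl vinyl ether
Product: 16 acetyl carbinol (3β-hydroxy and 3α-acetyl on the five-membered ring), via ethoxyvinyl carbinol 15 (not isolated)
Conditions: 14, t-BuLi, THF, −78 to 0 °C; then 13, −78 °C; then 0.5 M HCl, THF/H2O, 0 °C
Reagents that add atoms: water, O
Why: 1,2-Addition of 1-ethoxyvinyllithium (acetyl anion equivalent) to the enone carbonyl should occur anti to the C10 methyl, which stands perpendicular to the flat five-membered enone, placing the new hydroxyl β (C3 S), and mild acid then hydrolyses the enol ether to the methyl ketone.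

Step 8
Reactants: 16 acetyl carbinol
Product: 17 ring-expanded ketol (C3 ketone; 4β-hydroxy and 4α-methyl)
Conditions: Al(Ot-Bu)3 (1.2 equiv), PhMe, 60 °C; aq. Rochelle salt work-up
Reagents that add atoms: none
Why: Alkoxide exchange gives the aluminium alkoxide of the C3 hydroxyl, which chelates the acetyl oxygen (O–C3–C4=O syn-periplanar); with the alkoxide pushing and the coordinated carbonyl pulling, the alkenyl ring carbon C5 shifts with its bonding pair from C3 to the acetyl carbon C4, so that C3 becomes the ketone and C4 the tertiary aluminium alkoxide. The closest known reaction type is the α-ketol (acyloin) rearrangement that expands 1-acylcycloalkanols by one carbon, as in the aluminium alkoxide mediated D-homoannulation of 17-hydroxy-20-oxo steroids. No ring is closed by cyclisation: the five-membered ring C3–C2–C1–C10–C5 becomes six-membered ring A because C4 is inserted between C3 and C5 in a suprafacial 1,2-shift. The only new stereocenter, C4, is controlled by the C3 carbinol center set in step 7: in the chelate C5 lies over one face of the acetyl carbonyl and C2 over the other, and migration of C5 from the epimer with hydroxyl β and acetyl α should give 4β-OH/4α-CH3 (4R), a hydroxyl syn to the C10 methyl that an external oxidant would not deliver. The step needs migration of C5 and not of C2, which the substrate secures because C5 is sp2 and its π lobe on the acetyl-bearing face overlaps the carbonyl π* (alkenyl far above primary alkyl in migratory aptitude), and it needs to stop at 17, which relief of cyclopentane strain and the moderate temperature should allow before any slower methyl shift.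

Step 9
Reactants: 17 ring-expanded ketol
Product: 18 cis-3β,4β-diol
Conditions: NaBH4, MeOH, −40 °C
Reagents that add atoms: none
Why: Ketone reduction in which hydride should add axially from the α face, anti to the axial C4 hydroxyl (Felkin–Anh sense) and away from the C10 methyl, giving the equatorial 3β-hydroxyl cis to the 4β-hydroxyl (C3 S).

Step 10
Reactants: 18 diol; 19 angelic acid
Product: 20 3-O-angelate silyl ether
Conditions: 19, 2,4,6-trichlorobenzoyl chloride, Et3N, PhMe, rt; then 18, PhMe, 80 °C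
Reagents that add atoms: none
Why: Mixed-anhydride (Yamaguchi-type) acylation without a nucleophilic catalyst should acylate only the secondary hydroxyl (the tertiary C4 hydroxyl is too hindered) and avoids the addition–elimination pathway that isomerises Z to E.

Step 11
Reactants: 20 angelate silyl ether
Product: 21 primary allylic alcohol
Conditions: HF·pyridine, pyridine, THF, 0 °C to rt
Reagents that add atoms: none
Why: Fluoride-driven cleavage of the primary silyl ether under buffered conditions should leave the angelate and the tertiary allylic alcohol untouched.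

Step 12
Reactants: 21 allylic alcohol
Product: 22 enal (2-substituted acrolein)
Conditions: MnO2, CH2Cl2, rt
Reagents that add atoms: none
Why: Allylic oxidation with MnO2 is selective for the primary allylic alcohol, since the tertiary C4 alcohol cannot be oxidised.

Step 13
Reactants: 22 enal
Product: 24 target methyl ester CNP0283268.1, via acrylic acid 23 (not isolated)
Conditions: NaClO2, NaH2PO4, 2-methylbut-2-ene, t-BuOH/H2O, 0 °C to rt; then TMSCHN2, PhMe/MeOH, 0 °C
Reagents that add atoms: sodium chlorite, [Na+].[O-]Cl=O; (trimethylsilyl)diazomethane, C[Si](C)(C)C=[N+]=[N-]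
Why: Pinnick oxidation with a hypochlorite scavenger should convert the enal to the acid without touching the alkenes, and diazomethane released from TMSCHN2/MeOH methylates only the carboxylic acid.

**Compound list**

1 | (+)-dihydrocarvone, (2R,5R)-2-methyl-5-(prop-1-en-2-yl)cyclohexan-1-one | C=C(C)[C@H]1CC(=O)[C@H](C)CC1 | starting material
2 | (2R,5R)-5-(3-chloroprop-1-en-2-yl)-2-methylcyclohexan-1-one | C=C(CCl)[C@H]1CC(=O)[C@H](C)CC1 | intermediate
3 | 2-[(1R,4R)-4-methyl-3-oxocyclohexyl]prop-2-en-1-yl acetate (not isolated) | C=C(COC(C)=O)[C@H]1CC(=O)[C@H](C)CC1 | intermediate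
4 | (2R,5R)-5-(3-hydroxyprop-1-en-2-yl)-2-methylcyclohexan-1-one | C=C(CO)[C@H]1CC(=O)[C@H](C)CC1 | intermediate
5 | (2R,5R)-5-{3-[(tert-butyldiphenylsilyl)oxy]prop-1-en-2-yl}-2-methylcyclohexan-1-one | C=C(CO[Si](c1ccccc1)(c1ccccc1)C(C)(C)C)[C@H]1CC(=O)[C@H](C)CC1 | intermediate
6 | (R)-1-phenylethylamine | C[C@@H](N)c1ccccc1 | starting material
7 | acrylonitrile | C=CC#N | starting material
8 | N-[(1R)-1-phenylethyl] imine of 5, C2 epimers equilibrating through the enamine (not isolated) | C=C(CO[Si](c1ccccc1)(c1ccccc1)C(C)(C)C)[C@H]1CC(=N[C@H](C)c2ccccc2)C(C)CC1 | intermediate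
9 | N-[(1R)-1-phenylethyl] imine of 10 (not isolated) | C=C(CO[Si](c1ccccc1)(c1ccccc1)C(C)(C)C)[C@H]1CC(=N[C@H](C)c2ccccc2)[C@](C)(CCC#N)CC1 | intermediate
10 | 3-[(1S,4R)-4-{3-[(tert-butyldiphenylsilyl)oxy]prop-1-en-2-yl}-1-methyl-2-oxocyclohexyl]propanenitrile | C=C(CO[Si](c1ccccc1)(c1ccccc1)C(C)(C)C)[C@H]1CC(=O)[C@](C)(CCC#N)CC1 | intermediate
11 | cis-fused (3aS,6R,7aR)-6-{3-[(tert-butyldiphenylsilyl)oxy]prop-1-en-2-yl}-1-imino-3a-methyloctahydro-7aH-inden-7a-ol (not isolated) | C=C(CO[Si](c1ccccc1)(c1ccccc1)C(C)(C)C)[C@H]1C[C@]2(O)C(=N)CC[C@]2(C)CC1 | intermediate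
12 | cis-fused (3aS,6R,7aR)-6-{3-[(tert-butyldiphenylsilyl)oxy]prop-1-en-2-yl}-7a-hydroxy-3a-methyloctahydro-1H-inden-1-one | C=C(CO[Si](c1ccccc1)(c1ccccc1)C(C)(C)C)[C@H]1C[C@]2(O)C(=O)CC[C@]2(C)CC1 | intermediate
13 | (3aS,6R)-6-{3-[(tert-butyldiphenylsilyl)oxy]prop-1-en-2-yl}-3a-methyl-2,3,3a,4,5,6-hexahydro-1H-inden-1-one | C=C(CO[Si](c1ccccc1)(c1ccccc1)C(C)(C)C)[C@H]1C=C2C(=O)CC[C@]2(C)CC1 | intermediate
14 | ethyl vinyl ether | C=COCC | starting material
15 | (1S,3aS,6R)-6-{3-[(tert-butyldiphenylsilyl)oxy]prop-1-en-2-yl}-1-(1-ethoxyethenyl)-3a-methyl-2,3,3a,4,5,6-hexahydro-1H-inden-1-ol (not isolated) | C=C(CO[Si](c1ccccc1)(c1ccccc1)C(C)(C)C)[C@H]1C=C2[C@](O)(C(=C)OCC)CC[C@]2(C)CC1 | intermediate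
16 | 1-[(1S,3aS,6R)-6-{3-[(tert-butyldiphenylsilyl)oxy]prop-1-en-2-yl}-1-hydroxy-3a-methyl-2,3,3a,4,5,6-hexahydro-1H-inden-1-yl]ethan-1-one | C=C(CO[Si](c1ccccc1)(c1ccccc1)C(C)(C)C)[C@H]1C=C2[C@](O)(C(C)=O)CC[C@]2(C)CC1 | intermediate
17 | (1R,4aS,7R)-7-{3-[(tert-butyldiphenylsilyl)oxy]prop-1-en-2-yl}-1-hydroxy-1,4a-dimethyl-3,4,4a,5,6,7-hexahydronaphthalen-2(1H)-one | C=C(CO[Si](c1ccccc1)(c1ccccc1)C(C)(C)C)[C@H]1C=C2[C@](C)(CCC(=O)[C@]2(C)O)CC1 | intermediate
18 | (1R,2S,4aS,7R)-7-{3-[(tert-butyldiphenylsilyl)oxy]prop-1-en-2-yl}-1,4a-dimethyl-1,2,3,4,4a,5,6,7-octahydronaphthalene-1,2-diol | C=C(CO[Si](c1ccccc1)(c1ccccc1)C(C)(C)C)[C@H]1C=C2[C@](C)(CC[C@H](O)[C@]2(C)O)CC1 | intermediate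
19 | angelic acid, (Z)-2-methylbut-2-enoic acid | C/C=C(/C)C(=O)O | starting material
20 | (1R,2S,4aS,7R)-7-{3-[(tert-butyldiphenylsilyl)oxy]prop-1-en-2-yl}-1-hydroxy-1,4a-dimethyl-1,2,3,4,4a,5,6,7-octahydronaphthalen-2-yl (Z)-2-methylbut-2-enoate | C=C(CO[Si](c1ccccc1)(c1ccccc1)C(C)(C)C)[C@H]1C=C2[C@](C)(CC[C@H](OC(=O)/C(C)=C\C)[C@]2(C)O)CC1 | intermediate
21 | (1R,2S,4aS,7R)-1-hydroxy-7-(3-hydroxyprop-1-en-2-yl)-1,4a-dimethyl-1,2,3,4,4a,5,6,7-octahydronaphthalen-2-yl (Z)-2-methylbut-2-enoate | C=C(CO)[C@H]1C=C2[C@](C)(CC[C@H](OC(=O)/C(C)=C\C)[C@]2(C)O)CC1 | intermediate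
22 | (1R,2S,4aS,7R)-1-hydroxy-1,4a-dimethyl-7-(3-oxoprop-1-en-2-yl)-1,2,3,4,4a,5,6,7-octahydronaphthalen-2-yl (Z)-2-methylbut-2-enoate | C=C(C=O)[C@H]1C=C2[C@](C)(CC[C@H](OC(=O)/C(C)=C\C)[C@]2(C)O)CC1 | intermediate
23 | 2-[(2R,4aS,7S,8R)-8-hydroxy-4a,8-dimethyl-7-{[(Z)-2-methylbut-2-enoyl]oxy}-2,3,4,4a,5,6,7,8-octahydronaphthalen-2-yl]prop-2-enoic acid (not isolated) | C=C(C(=O)O)[C@H]1C=C2[C@](C)(CC[C@H](OC(=O)/C(C)=C\C)[C@]2(C)O)CC1 | intermediate
24 | methyl 2-[(2R,4aS,7S,8R)-8-hydroxy-4a,8-dimethyl-7-{[(Z)-2-methylbut-2-enoyl]oxy}-2,3,4,4a,5,6,7,8-octahydronaphthalen-2-yl]prop-2-enoate (CNP0283268.1) | C=C(C(=O)OC)[C@H]1C=C2[C@](C)(CC[C@H](OC(=O)/C(C)=C\C)[C@]2(C)O)CC1 | target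

**Step count and risks**

Total step count: 13. Longest linear sequence: 13 steps (from 1).

Steps most likely to fail:

1. Step 8. What may go wrong: migration of the saturated ring carbon C2 in place of C5, incomplete chelation that lets the acetyl group rotate and erodes the C4 configuration, and onward methyl shift of the product to the conjugated ketol. Fallback (ring A by annulation, C4 by Grignard addition): it sets out from 5. The imine 8 is combined with methyl vinyl ketone to give the Michael adduct imine F1, which aqueous acetic acid hydrolyses to the diketone F2. NaOMe/MeOH condenses this to the bicyclic enone F3. NaBH4/CeCl3 should give the 3β-allylic alcohol F4. VO(acac)2/t-BuOOH should epoxidise syn to the hydroxyl and give the 4β,5β-epoxy alcohol F5. Diethylaluminium 2,2,6,6-tetramethylpiperidide removes H-6 syn to the epoxide oxygen and opens it to the Δ5-3β,4β-diol F6. MnO2 oxidises only the allylic C4 hydroxyl to give the hydroxy enone F7. MeMgBr should then add to C4 from the α face, anti to the C10 methyl, and the sequence comes back to the route at diol 18.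

2. Step 4. What may go wrong: erosion of facial selectivity, because the auxiliary has to override the ring's own preference for attack cis to the C7 substituent, together with slow addition to the weak acceptor. Fallback (catalyst-controlled allylation and carbene-catalysed ring closure): it sets out from 5. TMSCl/NaI/Et3N in MeCN gives the more substituted silyl enol ether F8. Pd2(dba)3, (S)-t-BuPHOX (enantiomer chosen by analogy with 2-methylcyclohexanone), diallyl carbonate and Bu4N[Ph3SiF2] should give the α-allyl ketone F9 with the quaternary center set by the ligand. 9-BBN adds to the monosubstituted alkene to give the alkylborane F10, which NaBO3 oxidises to the primary alcohol F11. Dess–Martin periodinane gives the keto aldehyde F12. A triazolium-derived N-heterocyclic carbene (DBU, THF) closes the five-membered ring by intramolecular crossed benzoin reaction, and the sequence comes back to the route at ketol 12.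

3. Step 10. What may go wrong: slow acylation of the hindered secondary hydroxyl and Z-to-E isomerisation of the angeloyl group under the forcing conditions then needed. Fallback (build the Z-alkene on the ester): it sets out from 18. DCC/DMAP coupling with 2-[bis(2,2,2-trifluoroethoxy)phosphoryl]propanoic acid gives the phosphonate ester F13. KHMDS/18-crown-6 and acetaldehyde at −78 °C (Still–Gennari olefination) should give the Z-configured ester, and the sequence comes back to the route at 20.

**Further compounds**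

F1 | step 8 | N-[(1R)-1-phenylethyl] imine of F2 (Michael adduct of 8 with methyl vinyl ketone) | C=C(CO[Si](c1ccccc1)(c1ccccc1)C(C)(C)C)[C@H]1CC(=N[C@H](C)c2ccccc2)[C@](C)(CCC(C)=O)CC1
F2 | step 8 | (2S,5R)-5-{3-[(tert-butyldiphenylsilyl)oxy]prop-1-en-2-yl}-2-methyl-2-(3-oxobutyl)cyclohexan-1-one | C=C(CO[Si](c1ccccc1)(c1ccccc1)C(C)(C)C)[C@H]1CC(=O)[C@](C)(CCC(C)=O)CC1
F3 | step 8 | (4aS,7R)-7-{3-[(tert-butyldiphenylsilyl)oxy]prop-1-en-2-yl}-4a-methyl-4,4a,5,6,7,8-hexahydronaphthalen-2(3H)-one | C=C(CO[Si](c1ccccc1)(c1ccccc1)C(C)(C)C)[C@H]1CC2=CC(=O)CC[C@]2(C)CC1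
F4 | step 8 | (2S,4aS,7R)-7-{3-[(tert-butyldiphenylsilyl)oxy]prop-1-en-2-yl}-4a-methyl-2,3,4,4a,5,6,7,8-octahydronaphthalen-2-ol (3β-allylic alcohol) | C=C(CO[Si](c1ccccc1)(c1ccccc1)C(C)(C)C)[C@H]1CC2=C[C@@H](O)CC[C@]2(C)CC1
F5 | step 8 | 4β,5β-epoxy-3β-alcohol of F4 (epoxide syn to the hydroxyl and to the C10 methyl) | C=C(CO[Si](c1ccccc1)(c1ccccc1)C(C)(C)C)[C@H]1C[C@@]23O[C@H]3[C@@H](O)CC[C@]2(C)CC1
F6 | step 8 | Δ5-3β,4β-diol without the C4 methyl (12-silyloxy-15-nor-eudesma-5,11(13)-diene-3β,4β-diol) | C=C(CO[Si](c1ccccc1)(c1ccccc1)C(C)(C)C)[C@H]1C=C2[C@](C)(CC[C@H](O)[C@@H]2O)CC1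
F7 | step 8 | 3β-hydroxy-Δ5-4-ketone (12-silyloxy-3β-hydroxy-15-nor-eudesma-5,11(13)-dien-4-one) | C=C(CO[Si](c1ccccc1)(c1ccccc1)C(C)(C)C)[C@H]1C=C2[C@](C)(CC[C@H](O)C2=O)CC1
F8 | step 4 | more substituted trimethylsilyl enol ether of 5 | C=C(CO[Si](c1ccccc1)(c1ccccc1)C(C)(C)C)[C@H]1CC(O[Si](C)(C)C)=C(C)CC1
F9 | step 4 | (2S,5R)-2-allyl-5-{3-[(tert-butyldiphenylsilyl)oxy]prop-1-en-2-yl}-2-methylcyclohexan-1-one | C=C(CO[Si](c1ccccc1)(c1ccccc1)C(C)(C)C)[C@H]1CC(=O)[C@](C)(CC=C)CC1
F10 | step 4 | B-alkyl-9-borabicyclo[3.3.1]nonane adduct of F9 at the terminal allyl carbon | C=C(CO[Si](c1ccccc1)(c1ccccc1)C(C)(C)C)[C@H]1CC(=O)[C@](C)(CCCB2C3CCCC2CCC3)CC1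
F11 | step 4 | (2S,5R)-5-{3-[(tert-butyldiphenylsilyl)oxy]prop-1-en-2-yl}-2-(3-hydroxypropyl)-2-methylcyclohexan-1-one | C=C(CO[Si](c1ccccc1)(c1ccccc1)C(C)(C)C)[C@H]1CC(=O)[C@](C)(CCCO)CC1
F12 | step 4 | 3-[(1S,4R)-4-{3-[(tert-butyldiphenylsilyl)oxy]prop-1-en-2-yl}-1-methyl-2-oxocyclohexyl]propanal | C=C(CO[Si](c1ccccc1)(c1ccccc1)C(C)(C)C)[C@H]1CC(=O)[C@](C)(CCC=O)CC1
F13 | step 10 | 3-O-{2-[bis(2,2,2-trifluoroethoxy)phosphoryl]propanoyl} ester of diol 18 | C=C(CO[Si](c1ccccc1)(c1ccccc1)C(C)(C)C)[C@H]1C=C2[C@](C)(CC[C@H](OC(=O)C(C)P(=O)(OCC(F)(F)F)OCC(F)(F)F)[C@]2(C)O)CC1
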